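**Plan**
1. Retrosynthesis: the two late C–acyl bonds are cut first (ring B C1–CO, ring A C5–CO), then three bonds of the central ring B (C1–C2, C3–C4, C4–C5). This leaves a ring C arm and a ring A arm.
2. Enabling feature: ring B carries oxygen on C2, C4 and C6 and carbon or hydrogen on C1, C3 and C5. C4, C5, C6, C1 and O6 map onto a 3-alkoxy vinylketene (from a cyclobutenone bearing CH2–ring C); C2, C3 and O2 map onto a silyl ynol ether bearing CH2–ring A.
3. Forward: rings A and C both come from 2-methylphloroglucinol. The ring C arm (butyryl in place, methoxy between methyl and bridge) becomes an arylpropanoic acid and then a 3-benzyloxy-4-(arylmethyl)cyclobutenone. The ring A arm (methoxy between methyl and the still open C5) becomes a propargyl arene and then a triisopropylsilyl ynol ether.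
4. Ring B is closed last by thermal benzannulation of the two arms. Desilylation, hydrogenolysis and a twofold Hoesch acylation at the two open ring carbons complete the target.
5. Stereochemistry: the target has no stereocentre. The only stereocentre on the route (C4 of the cyclobutenone) is racemic and becomes aromatic.

Key step: step 14

Remark: ring B is the central ring (C1 butyryl, C3 bridge to ring A, C5 bridge to ring C). ArC = 2,4-bis(benzyloxy)-3-butanoyl-6-methoxy-5-methylphenyl; ArA = 2,6-bis(benzyloxy)-4-methoxy-3-methylphenyl.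

**Ring C arm**

Step 1
Reactants: 1 2-methylbenzene-1,3,5-triol; 2 butanoyl chloride
Product: 3 1-(2,4,6-trihydroxy-3-methylphenyl)butan-1-one
Conditions: AlCl3, PhNO2, 0 → 50 °C; aq. HCl
Reagents that add atoms: none
Why: Friedel–Crafts acylation at one of the two equivalent open ring carbons, after which the chelated ketone should deactivate the ring against a second acylation.

Step 2
Reactants: 3 1-(2,4,6-trihydroxy-3-methylphenyl)butan-1-one
Product: 4 1-(2,6-dihydroxy-4-methoxy-3-methylphenyl)butan-1-one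
Conditions: MeI (1.05 equiv), K2CO3 (1.0 equiv), acetone, rt
Reagents that add atoms: iodomethane, CI
Why: Williamson ether synthesis in which one equivalent of base should select the 4-hydroxyl, the most acidic one (para to the ketone) and the only one not hydrogen-bonded to the carbonyl group.

Step 3
Reactants: 4 1-(2,6-dihydroxy-4-methoxy-3-methylphenyl)butan-1-one
Product: 6 3-butanoyl-2,4-dihydroxy-6-methoxy-5-methylbenzaldehyde, via α-chloro ether 5 (not isolated)
Conditions: Cl2CHOMe, TiCl4, CH2Cl2, −10 → 0 °C; then aq. HCl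
Reagents that add atoms: dichloromethyl methyl ether, COC(Cl)Cl; water, O
Why: Rieche formylation at the only open ring carbon, preferred to Vilsmeier conditions because those can turn an ortho-hydroxyaryl ketone into a chromone, with the aqueous work-up hydrolysing 5 to the aldehyde.

Step 4
Reactants: 6 3-butanoyl-2,4-dihydroxy-6-methoxy-5-methylbenzaldehyde
Product: 7 2,4-bis(benzyloxy)-3-butanoyl-6-methoxy-5-methylbenzaldehyde
Conditions: BnBr, K2CO3, DMF, 70 °C
Reagents that add atoms: benzyl bromide, BrCc1ccccc1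
Why: Williamson O-benzylation under forcing conditions, needed because both hydroxyls are chelated to carbonyl groups, with C-alkylation excluded because no ring carbon is open.

Step 5
Reactants: 7 2,4-bis(benzyloxy)-3-butanoyl-6-methoxy-5-methylbenzaldehyde; 8 Meldrum's acid
Product: 11 3-[2,4-bis(benzyloxy)-3-butanoyl-6-methoxy-5-methylphenyl]propanoic acid, via arylidene Meldrum's acid 9 (not isolated), via arylmethyl Meldrum's acid 10 (not isolated)
Conditions: HCO2H–Et3N (5:2), 95–100 °C
Reagents that add atoms: none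
Why: Knoevenagel condensation, conjugate reduction of 9 by formate and hydrolysis–decarboxylation of 10 proceed in one flask in triethylammonium formate, conditions that should leave the benzyl ethers and the hindered ketone untouched.

Step 6
Reactants: 12 benzyl alcohol; 13 trichloroethylene
Product: 16 benzyl ethynyl ether, via dichlorovinyl ether 14 (not isolated), via lithium benzyloxyacetylide 15 (not isolated)
Conditions: KH, THF, 0 °C; 13, −50 °C → rt; n-BuLi (2.3 equiv), −78 → −40 °C; MeOH, −78 °C; kept as a cold solution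
Reagents that add atoms: none
Why: Addition–elimination of the potassium alkoxide on trichloroethylene, then n-BuLi-induced dehydrochlorination and chlorine–lithium exchange, is the standard synthesis of terminal ynol ethers; the product is kept cold because benzyl ynol ethers rearrange on warming.

Step 7
Reactants: 11 3-[2,4-bis(benzyloxy)-3-butanoyl-6-methoxy-5-methylphenyl]propanoic acid; 16 benzyl ethynyl ether
Product: 19 3-(benzyloxy)-4-{[2,4-bis(benzyloxy)-3-butanoyl-6-methoxy-5-methylphenyl]methyl}cyclobut-2-en-1-one (racemic), via acid chloride 17 (not isolated), via ketene 18 (not isolated)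
Conditions: (COCl)2, cat. DMF, CH2Cl2, 0 °C → rt, evaporate; then 16 (3 equiv), Et3N (slow addition), CH2Cl2, 0 °C → rt
Reagents that add atoms: none
Why: Dehydrochlorination of 17 gives aldoketene 18, which undergoes ketene–alkoxyalkyne [2+2] cycloaddition with 16, the ketene carbonyl carbon bonding to the nucleophilic CH terminus of the ynol ether so that benzyloxy ends on C3 and the arylmethyl group on C4; the new stereocentre C4 forms racemic.

**Ring A arm**

Step 8
Reactants: 1 2-methylbenzene-1,3,5-triol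
Product: 21 2,4,6-trihydroxy-3-methylbenzaldehyde, via iminium chloride 20 (not isolated)
Conditions: POCl3, DMF, EtOAc, 0 °C → rt; then H2O, 50 °C
Reagents that add atoms: N,N-dimethylformamide, CN(C)C=O; water, O
Why: Vilsmeier–Haack formylation of the electron-rich triol at either of its two equivalent open carbons, the iminium salt 20 being hydrolysed on aqueous work-up.

Step 9
Reactants: 21 2,4,6-trihydroxy-3-methylbenzaldehyde
Product: 22 2,6-dihydroxy-4-methoxy-3-methylbenzaldehyde
Conditions: MeI (1.05 equiv), K2CO3 (1.0 equiv), acetone, rt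
Reagents that add atoms: iodomethane, CI
Why: Williamson ether synthesis, selective for the 4-hydroxyl because it is para to the aldehyde and the only hydroxyl not chelated to it.

Step 10
Reactants: 22 2,6-dihydroxy-4-methoxy-3-methylbenzaldehyde
Product: 23 2,6-bis(benzyloxy)-4-methoxy-3-methylbenzaldehyde
Conditions: BnBr, K2CO3, DMF, 70 °C
Reagents that add atoms: benzyl bromide, BrCc1ccccc1
Why: Williamson O-benzylation of the two chelated hydroxyls under forcing conditions.

Step 11
Reactants: 23 2,6-bis(benzyloxy)-4-methoxy-3-methylbenzaldehyde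
Product: 25 2-[2,6-bis(benzyloxy)-4-methoxy-3-methylphenyl]acetaldehyde, via enol ether 24 (not isolated)
Conditions: Ph3P(Cl)CH2OMe, KOt-Bu, THF, 0 °C → rt; then 2 M HCl, THF, rt
Reagents that add atoms: (methoxymethyl)triphenylphosphonium chloride, COC[P+](c1ccccc1)(c1ccccc1)c1ccccc1.[Cl-]; water, O
Why: Wittig methoxymethylenation followed by acid hydrolysis of enol ether 24 is a standard one-carbon homologation of an aldehyde, and benzyl aryl ethers are stable to the dilute acid.

Step 12
Reactants: 25 2-[2,6-bis(benzyloxy)-4-methoxy-3-methylphenyl]acetaldehyde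
Product: 26 1,3-bis(benzyloxy)-5-methoxy-4-methyl-2-(prop-2-yn-1-yl)benzene
Conditions: dimethyl (1-diazo-2-oxopropyl)phosphonate, K2CO3, MeOH, 0 °C → rt
Reagents that add atoms: dimethyl (1-diazo-2-oxopropyl)phosphonate, COP(=O)(OC)C(=[N+]=[N-])C(C)=O
Why: Seyferth–Gilbert homologation with the Ohira–Bestmann reagent converts the aldehyde into the terminal alkyne under mild carbonate conditions that should not isomerise the propargylic arene.

Step 13
Reactants: 26 1,3-bis(benzyloxy)-5-methoxy-4-methyl-2-(prop-2-yn-1-yl)benzene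
Product: 28 triisopropyl{[3-(2,6-bis(benzyloxy)-4-methoxy-3-methylphenyl)prop-1-yn-1-yl]oxy}silane, via lithium ynolate 27 (not isolated)
Conditions: n-BuLi, THF, −78 °C; t-BuOOLi (from t-BuOOH and LiN(SiMe3)2), −78 → 0 °C; TIPSOTf, −78 → 0 °C
Reagents that add atoms: tert-butyl hydroperoxide, CC(C)(C)OO; triisopropylsilyl trifluoromethanesulfonate, CC(C)[Si](OS(=O)(=O)C(F)(F)F)(C(C)C)C(C)C
Why: Oxidation of the lithium acetylide by lithium tert-butyl peroxide gives ynolate 27, which the bulky silyl triflate traps on oxygen, a known preparation of triisopropylsilyl ynol ethers from terminal alkynes.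

**Union and completion**

Step 14
Reactants: 19 3-(benzyloxy)-4-(ArC-methyl)cyclobut-2-en-1-one (racemic); 28 triisopropylsilyl ynol ether of the ring A arm
Product: 33 3-(benzyloxy)-2-(ArC-methyl)-6-(ArA-methyl)-5-[(triisopropylsilyl)oxy]phenol (ring B: O2 silyl ether, O4 free, O6 benzyl ether, C1 unsubstituted), via vinylketene 29 (not isolated), via vinylcyclobutenone 30 (not isolated), via dienylketene 31 (not isolated), via cyclohexadienone 32 (not isolated)
Conditions: PhMe (degassed), 80 → 110 °C, sealed tube, 28 (1.5 equiv)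
Reagents that add atoms: none
Why: Danheiser-type benzannulation: thermal conrotatory 4π ring opening of 19 gives vinylketene 29, whose ketene C=C adds [2+2] to ynol ether 28 to give 4-vinylcyclobutenone 30, and reversible 4π opening of 30 gives dienylketene 31, which closes to dienone 32 and tautomerises to phenol 33. The closest known reaction type is the aromatic annulation of cyclobutenones with triisopropylsilyl ynol ethers to resorcinol monosilyl ethers, extended here by a 3-benzyloxy group that supplies the third ring oxygen. Ring B is the only ring closed, by thermal disrotatory 6π electrocyclisation of 31 (bond C4–C5) after the [2+2] step has joined C3–C4 and C1–C2. No stereocentre is created, and the racemic C4 of 19 becomes an aromatic carbon. The step needs regioselectivity in the [2+2] addition: the electrophilic ketene carbonyl carbon must bond to the nucleophilic β-carbon of the ynol ether (the one bearing CH2–ring A) and the ketene α-carbon to the silyloxy carbon, which the polarisation of the O–C≡C unit secures. Ring C is fully substituted and its ketone is shielded by two ortho benzyloxy groups, so the arm should not intercept either ketene, and aromatisation makes the cascade irreversible.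

Step 15
Reactants: 33 ring B phenol with O2 silyl ether
Product: 34 5-(benzyloxy)-4-(ArC-methyl)-2-(ArA-methyl)benzene-1,3-diol
Conditions: Bu4NF, AcOH, THF, 0 °C
Reagents that add atoms: none
Why: Fluoride-induced cleavage of the aryl silyl ether, buffered with acetic acid so that the electron-rich phenoxide is not left under basic conditions.

Step 16
Reactants: 34 5-(benzyloxy)-4-(ArC-methyl)-2-(ArA-methyl)benzene-1,3-diol
Product: 35 1-[3-({3-[(2,6-dihydroxy-4-methoxy-3-methylphenyl)methyl]-2,4,6-trihydroxyphenyl}methyl)-2,6-dihydroxy-4-methoxy-5-methylphenyl]butan-1-one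
Conditions: H2 (1 atm), Pd/C, EtOAc–MeOH, rt; product handled under argon
Reagents that add atoms: none
Why: Hydrogenolysis of the five benzyl ethers over palladium on carbon, under which the doubly ortho-oxygenated aryl ketone and the diarylmethane C–C bonds should persist.

Step 17
Reactants: 35 heptaphenol with ring B C1 and ring A C5 open
Product: 37 1-{3-[(3-butanoyl-2,6-dihydroxy-4-methoxy-5-methylphenyl)methyl]-5-[(3-butanoyl-2,4-dihydroxy-6-methoxy-5-methylphenyl)methyl]-2,4,6-trihydroxyphenyl}butan-1-one (target), via bis-ketiminium chloride 36 (not isolated)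
Conditions: PrCN (excess), ZnCl2 (cat.), HCl (g), Et2O, 0 °C → rt; then H2O, 70 °C
Reagents that add atoms: butanenitrile, CCCC#N; water, O
Why: Twofold Hoesch acylation, in which the nitrilium electrophile should attack the only open carbon of ring B (C1) and of ring A (C5) C-selectively and without a Lewis acid that cleaves aryl methyl ethers, ring C having no open carbon, and hydrolysis of 36 gives the two ketones.

**Compound list**
1 | 2-methylbenzene-1,3,5-triol (2-methylphloroglucinol) | Cc1c(O)cc(O)cc1O | starting material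
2 | butanoyl chloride | CCCC(Cl)=O | starting material
3 | 1-(2,4,6-trihydroxy-3-methylphenyl)butan-1-one | CCCC(=O)c1c(O)cc(O)c(C)c1O | intermediate
4 | 1-(2,6-dihydroxy-4-methoxy-3-methylphenyl)butan-1-one | CCCC(=O)c1c(O)cc(OC)c(C)c1O | intermediate
5 | 1-{3-[chloro(methoxy)methyl]-2,6-dihydroxy-4-methoxy-5-methylphenyl}butan-1-one (racemic) | CCCC(=O)c1c(O)c(C(Cl)OC)c(OC)c(C)c1O | intermediate (not isolated)
6 | 3-butanoyl-2,4-dihydroxy-6-methoxy-5-methylbenzaldehyde | CCCC(=O)c1c(O)c(C=O)c(OC)c(C)c1O | intermediate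
7 | 2,4-bis(benzyloxy)-3-butanoyl-6-methoxy-5-methylbenzaldehyde | CCCC(=O)c1c(OCc2ccccc2)c(C=O)c(OC)c(C)c1OCc1ccccc1 | intermediate
8 | 2,2-dimethyl-1,3-dioxane-4,6-dione (Meldrum's acid) | CC1(C)OC(=O)CC(=O)O1 | starting material
9 | 5-{[2,4-bis(benzyloxy)-3-butanoyl-6-methoxy-5-methylphenyl]methylidene}-2,2-dimethyl-1,3-dioxane-4,6-dione | CCCC(=O)c1c(OCc2ccccc2)c(C=C2C(=O)OC(C)(C)OC2=O)c(OC)c(C)c1OCc1ccccc1 | intermediate (not isolated)
10 | 5-{[2,4-bis(benzyloxy)-3-butanoyl-6-methoxy-5-methylphenyl]methyl}-2,2-dimethyl-1,3-dioxane-4,6-dione | CCCC(=O)c1c(OCc2ccccc2)c(CC2C(=O)OC(C)(C)OC2=O)c(OC)c(C)c1OCc1ccccc1 | intermediate (not isolated)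
11 | 3-[2,4-bis(benzyloxy)-3-butanoyl-6-methoxy-5-methylphenyl]propanoic acid | CCCC(=O)c1c(OCc2ccccc2)c(CCC(=O)O)c(OC)c(C)c1OCc1ccccc1 | intermediate
12 | benzyl alcohol | OCc1ccccc1 | starting material
13 | trichloroethylene | ClC=C(Cl)Cl | starting material
14 | benzyl (E)-1,2-dichloroethenyl ether | Cl/C=C(\OCc1ccccc1)Cl | intermediate (not isolated)
15 | [(benzyloxy)ethynyl]lithium | [Li]C#COCc1ccccc1 | intermediate (not isolated)
16 | benzyl ethynyl ether | C#COCc1ccccc1 | intermediate
17 | 3-[2,4-bis(benzyloxy)-3-butanoyl-6-methoxy-5-methylphenyl]propanoyl chloride | CCCC(=O)c1c(OCc2ccccc2)c(CCC(Cl)=O)c(OC)c(C)c1OCc1ccccc1 | intermediate (not isolated)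
18 | 3-[2,4-bis(benzyloxy)-3-butanoyl-6-methoxy-5-methylphenyl]prop-1-en-1-one (ketene) | CCCC(=O)c1c(OCc2ccccc2)c(CC=C=O)c(OC)c(C)c1OCc1ccccc1 | intermediate (not isolated)
19 | 3-(benzyloxy)-4-{[2,4-bis(benzyloxy)-3-butanoyl-6-methoxy-5-methylphenyl]methyl}cyclobut-2-en-1-one (racemic) | O=C1C=C(OCc2ccccc2)C1Cc1c(OCc2ccccc2)c(C(=O)CCC)c(OCc2ccccc2)c(C)c1OC | intermediate
20 | N-methyl-N-[(2,4,6-trihydroxy-3-methylphenyl)methylidene]methanaminium chloride | Cc1c(O)cc(O)c(C=[N+](C)C)c1O.[Cl-] | intermediate (not isolated)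
21 | 2,4,6-trihydroxy-3-methylbenzaldehyde | Cc1c(O)cc(O)c(C=O)c1O | intermediate
22 | 2,6-dihydroxy-4-methoxy-3-methylbenzaldehyde | Cc1c(OC)cc(O)c(C=O)c1O | intermediate
23 | 2,6-bis(benzyloxy)-4-methoxy-3-methylbenzaldehyde | Cc1c(OC)cc(OCc2ccccc2)c(C=O)c1OCc1ccccc1 | intermediate
24 | 1,3-bis(benzyloxy)-5-methoxy-2-(2-methoxyethenyl)-4-methylbenzene (E/Z mixture) | COC=Cc1c(OCc2ccccc2)c(C)c(OC)cc1OCc1ccccc1 | intermediate (not isolated)
25 | 2-[2,6-bis(benzyloxy)-4-methoxy-3-methylphenyl]acetaldehyde | O=CCc1c(OCc2ccccc2)c(C)c(OC)cc1OCc1ccccc1 | intermediate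
26 | 1,3-bis(benzyloxy)-5-methoxy-4-methyl-2-(prop-2-yn-1-yl)benzene | C#CCc1c(OCc2ccccc2)c(C)c(OC)cc1OCc1ccccc1 | intermediate
27 | lithium 3-[2,6-bis(benzyloxy)-4-methoxy-3-methylphenyl]prop-1-yn-1-olate | [Li]OC#CCc1c(OCc2ccccc2)c(C)c(OC)cc1OCc1ccccc1 | intermediate (not isolated)
28 | triisopropyl{[3-(2,6-bis(benzyloxy)-4-methoxy-3-methylphenyl)prop-1-yn-1-yl]oxy}silane | CC(C)[Si](OC#CCc1c(OCc2ccccc2)c(C)c(OC)cc1OCc1ccccc1)(C(C)C)C(C)C | intermediate
29 | (3Z)-3-(benzyloxy)-5-[2,4-bis(benzyloxy)-3-butanoyl-6-methoxy-5-methylphenyl]penta-1,3-dien-1-one (vinylketene) | O=C=C/C(OCc1ccccc1)=C/Cc1c(OCc2ccccc2)c(C(=O)CCC)c(OCc2ccccc2)c(C)c1OC | intermediate (not isolated)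
30 | 4-[(1Z)-1-(benzyloxy)-3-ArC-prop-1-en-1-yl]-2-(ArA-methyl)-3-[(triisopropylsilyl)oxy]cyclobut-2-en-1-one (racemic) | O=C1C(Cc2c(OCc3ccccc3)c(C)c(OC)cc2OCc2ccccc2)=C(O[Si](C(C)C)(C(C)C)C(C)C)C1/C(OCc1ccccc1)=C/Cc1c(OCc2ccccc2)c(C(=O)CCC)c(OCc2ccccc2)c(C)c1OC | intermediate (not isolated)
31 | (3E,5Z)-5-(benzyloxy)-7-ArC-2-(ArA-methyl)-3-[(triisopropylsilyl)oxy]hepta-1,3,5-trien-1-one (dienylketene) | O=C=C(Cc1c(OCc2ccccc2)c(C)c(OC)cc1OCc1ccccc1)/C(O[Si](C(C)C)(C(C)C)C(C)C)=C\C(OCc1ccccc1)=C\Cc1c(OCc2ccccc2)c(C(=O)CCC)c(OCc2ccccc2)c(C)c1OC | intermediate (not isolated)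
32 | 5-(benzyloxy)-6-(ArC-methyl)-2-(ArA-methyl)-3-[(triisopropylsilyl)oxy]cyclohexa-2,4-dien-1-one (racemic) | O=C1C(Cc2c(OCc3ccccc3)c(C)c(OC)cc2OCc2ccccc2)=C(O[Si](C(C)C)(C(C)C)C(C)C)C=C(OCc2ccccc2)C1Cc1c(OCc2ccccc2)c(C(=O)CCC)c(OCc2ccccc2)c(C)c1OC | intermediate (not isolated)
33 | 3-(benzyloxy)-2-(ArC-methyl)-6-(ArA-methyl)-5-[(triisopropylsilyl)oxy]phenol | c1c(O[Si](C(C)C)(C(C)C)C(C)C)c(Cc2c(OCc3ccccc3)c(C)c(OC)cc2OCc2ccccc2)c(O)c(Cc2c(OCc3ccccc3)c(C(=O)CCC)c(OCc3ccccc3)c(C)c2OC)c1OCc1ccccc1 | intermediate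
34 | 5-(benzyloxy)-4-(ArC-methyl)-2-(ArA-methyl)benzene-1,3-diol | Oc1cc(OCc2ccccc2)c(Cc2c(OCc3ccccc3)c(C(=O)CCC)c(OCc3ccccc3)c(C)c2OC)c(O)c1Cc1c(OCc2ccccc2)c(C)c(OC)cc1OCc1ccccc1 | intermediate
35 | 1-[3-({3-[(2,6-dihydroxy-4-methoxy-3-methylphenyl)methyl]-2,4,6-trihydroxyphenyl}methyl)-2,6-dihydroxy-4-methoxy-5-methylphenyl]butan-1-one | Oc1cc(O)c(Cc2c(O)c(C(=O)CCC)c(O)c(C)c2OC)c(O)c1Cc1c(O)c(C)c(OC)cc1O | intermediate
36 | bis-ketiminium dichloride of 37 (C(=NH2+)Pr on ring B C1 and ring A C5, ring C ketone unchanged) | CCCC(=[NH2+])c1c(O)c(Cc2c(O)c(C)c(OC)c(C(=[NH2+])CCC)c2O)c(O)c(Cc2c(O)c(C(=O)CCC)c(O)c(C)c2OC)c1O.[Cl-].[Cl-] | intermediate (not isolated)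
37 | 1-{3-[(3-butanoyl-2,6-dihydroxy-4-methoxy-5-methylphenyl)methyl]-5-[(3-butanoyl-2,4-dihydroxy-6-methoxy-5-methylphenyl)methyl]-2,4,6-trihydroxyphenyl}butan-1-one | CCCC(=O)c1c(O)c(Cc2c(O)c(C)c(OC)c(C(=O)CCC)c2O)c(O)c(Cc2c(O)c(C(=O)CCC)c(O)c(C)c2OC)c1O | target

**Step count**
Total: 17 steps. Longest linear sequence: 10 steps (steps 1–5, 7, 14–17; the ring A branch, steps 8–13 then 14–17, is equally long).

**Steps most likely to fail**

Step 14. The alkoxy vinylketene may be lost to self-addition, or the cascade may stall at the crowded ring-opening and 6π stages before the hexasubstituted ring B closes. The fallback gives up the pericyclic ring construction and brings ring B in preformed; it sets out from 7 and 23 and returns to the route at 35. NaBH4 (MeOH–THF, 0 °C) should reduce the aldehyde of 7 in preference to its hindered ketone, giving 1-[2,6-bis(benzyloxy)-3-(hydroxymethyl)-4-methoxy-5-methylphenyl]butan-1-one F1. Under Sc(OTf)3 catalysis in MeCN at rt, F1 should ionise to a trialkoxybenzyl cation and alkylate an excess of commercial phloroglucinol (Friedel–Crafts benzylation), giving 1-{2,6-bis(benzyloxy)-4-methoxy-3-methyl-5-[(2,4,6-trihydroxyphenyl)methyl]phenyl}butan-1-one F2. Reduction of 23 in the same way gives [2,6-bis(benzyloxy)-4-methoxy-3-methylphenyl]methanol F3, which alkylates F2 (used in excess, at either of its two equivalent open carbons) to give the doubly bridged triol 1-[2,6-bis(benzyloxy)-3-({3-[(2,6-bis(benzyloxy)-4-methoxy-3-methylphenyl)methyl]-2,4,6-trihydroxyphenyl}methyl)-4-methoxy-5-methylphenyl]butan-1-one F4. Hydrogenolysis (H2, Pd/C) of F4 gives 35. The price is reversible arene–CH2 bond formation and statistical over-alkylation, which the main route avoids.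

Step 17. Protonation of the electron-rich rings under HCl and ZnCl2 may reverse the aryl–CH2 bonds and scramble the bridges, or the second acylation at the hindered ring A carbon may stall. The fallback moves the acyl groups from oxygen to carbon without acid; it sets out from 35 and returns at 37. Butanoic anhydride, pyridine and catalytic DMAP should give the hepta-O-butanoyl derivative of 35 F5. A photo-Fries rearrangement (254 nm, MeCN, rt) can deliver acyl groups only to the two open carbons, ring B C1 and ring A C5, giving the penta-O-butanoate of 37 F6 (shown for migration from ring B O2 and ring A O6; other positional isomers converge in the next operation). Brief methanolysis of the remaining aryl esters (K2CO3, MeOH, 0 °C) gives 37.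

Step 7. The monosubstituted ketene may dimerise, the acid chloride may lactonise onto an ortho ether oxygen, or the heat-sensitive benzyl ynol ether may rearrange before it cycloadds. The fallback reaches vinylketene 29 without a cyclobutenone and without the ynol ether 16; it sets out from 17 and returns at 33. Acid chloride 17 with Ph3P=CHCO2Et and Et3N (CH2Cl2, rt; Wittig reaction of ketene 18) should give ethyl 5-ArC-penta-2,3-dienoate F7. DABCO-catalysed β-addition of benzyl alcohol (oxa-Michael) gives ethyl (2E)-3-(benzyloxy)-5-ArC-pent-2-enoate F8. LiOH in aqueous THF gives (2E)-3-(benzyloxy)-5-ArC-pent-2-enoic acid F9, and (COCl)2 gives (2E)-3-(benzyloxy)-5-ArC-pent-2-enoyl chloride F10. Treating F10 with Et3N in the presence of 28 at rt should cause 1,4-dehydrochlorination to vinylketene 29, which is trapped as 30; heating in toluene then completes the cascade to 33. The same detour serves if 19 forms but opens only at temperatures that 28 does not survive.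

**Further compounds**
F1 | step 14 | 1-[2,6-bis(benzyloxy)-3-(hydroxymethyl)-4-methoxy-5-methylphenyl]butan-1-one | CCCC(=O)c1c(OCc2ccccc2)c(CO)c(OC)c(C)c1OCc1ccccc1
F2 | step 14 | 1-{2,6-bis(benzyloxy)-4-methoxy-3-methyl-5-[(2,4,6-trihydroxyphenyl)methyl]phenyl}butan-1-one | CCCC(=O)c1c(OCc2ccccc2)c(Cc2c(O)cc(O)cc2O)c(OC)c(C)c1OCc1ccccc1
F3 | step 14 | [2,6-bis(benzyloxy)-4-methoxy-3-methylphenyl]methanol | Cc1c(OC)cc(OCc2ccccc2)c(CO)c1OCc1ccccc1
F4 | step 14 | 1-[2,6-bis(benzyloxy)-3-({3-[(2,6-bis(benzyloxy)-4-methoxy-3-methylphenyl)methyl]-2,4,6-trihydroxyphenyl}methyl)-4-methoxy-5-methylphenyl]butan-1-one | Oc1cc(O)c(Cc2c(OCc3ccccc3)c(C(=O)CCC)c(OCc3ccccc3)c(C)c2OC)c(O)c1Cc1c(OCc2ccccc2)c(C)c(OC)cc1OCc1ccccc1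
F5 | step 17 | hepta-O-butanoyl derivative of 35 | CCCC(=O)Oc1cc(OC(=O)CCC)c(Cc2c(OC(=O)CCC)c(C(=O)CCC)c(OC(=O)CCC)c(C)c2OC)c(OC(=O)CCC)c1Cc1c(OC(=O)CCC)c(C)c(OC)cc1OC(=O)CCC
F6 | step 17 | penta-O-butanoate of 37 with free hydroxyls on ring B C2 and ring A C6 | CCCC(=O)c1c(O)c(Cc2c(OC(=O)CCC)c(C)c(OC)c(C(=O)CCC)c2O)c(OC(=O)CCC)c(Cc2c(OC(=O)CCC)c(C(=O)CCC)c(OC(=O)CCC)c(C)c2OC)c1OC(=O)CCC
F7 | step 7 | ethyl 5-[2,4-bis(benzyloxy)-3-butanoyl-6-methoxy-5-methylphenyl]penta-2,3-dienoate (racemic) | CCOC(=O)C=C=CCc1c(OCc2ccccc2)c(C(=O)CCC)c(OCc2ccccc2)c(C)c1OC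
F8 | step 7 | ethyl (2E)-3-(benzyloxy)-5-[2,4-bis(benzyloxy)-3-butanoyl-6-methoxy-5-methylphenyl]pent-2-enoate | CCOC(=O)/C=C(/OCc1ccccc1)CCc1c(OCc2ccccc2)c(C(=O)CCC)c(OCc2ccccc2)c(C)c1OC
F9 | step 7 | (2E)-3-(benzyloxy)-5-[2,4-bis(benzyloxy)-3-butanoyl-6-methoxy-5-methylphenyl]pent-2-enoic acid | OC(=O)/C=C(/OCc1ccccc1)CCc1c(OCc2ccccc2)c(C(=O)CCC)c(OCc2ccccc2)c(C)c1OC
F10 | step 7 | (2E)-3-(benzyloxy)-5-[2,4-bis(benzyloxy)-3-butanoyl-6-methoxy-5-methylphenyl]pent-2-enoyl chloride | ClC(=O)/C=C(/OCc1ccccc1)CCc1c(OCc2ccccc2)c(C(=O)CCC)c(OCc2ccccc2)c(C)c1OC
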